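Remark on the chemistry: the benzofuran phenol is carried as a triisopropylsilyl ether, not as an acetal, so that the route never needs acid once the two ortho-prenylphenol units exist. Benzofuran-6-ol, methyl 2,4,6-trihydroxybenzoate and 2-methylbut-3-en-2-ol are assumed to be purchasable.

Locants used below: benzofuran O1, C2, C3, C3a, C4–C7, C7a (ring A = benzo ring, ring C = furan ring); pendant aryl ring B = C1'–C6'; prenyl carbons C1''–C3''.

## Analysis of the target

Mulberrofuran V (16) is a 2-arylbenzofuran with a hydroxyl on C6 and, on C2, a pentasubstituted benzene ring B. Ring B carries hydroxyls on C3' and C5', 3-methylbut-2-enyl (prenyl) groups on C2' and C6', and its only hydrogen on C4'. There is no stereocentre: the prenyl double bonds end in two methyl groups, and ring B is symmetric about the C1'–C4' line, so the hindered C2–C1' axis cannot be stereogenic either. The sensitive parts are the three free phenols (an oxidation-prone resorcinol and a benzofuranol), the electron-rich C2=C3 bond, and above all the two ortho-prenylphenol units, which close to 2,2-dimethylchromans under protic or Lewis acid. The difficulty is positional and steric. The prenyl groups must go to the two carbons that flank the biaryl bond, not to C4' (the most nucleophilic carbon of the resorcinol), to C3 of the benzofuran or to oxygen. The finished C2–C1' bond also lies between two ortho substituents. The strategy rests on one feature: each prenyl CH2 (C1'') is bonded to a ring carbon (C2' or C6') that is ortho to a phenolic oxygen (on C3' or C5'). That is the pattern an aromatic Claisen rearrangement of a 1,1-dimethylallyl ether leaves behind. The only other ortho carbon, C4', is shared by both oxygens and can carry a carboxyl group that is lost at the end; this also makes ring B available as methyl 2,4,6-trihydroxybenzoate (5).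

## Retrosynthetic reasoning

**16 back to 13.** The hydrogen on C4' is traced back to a carboxyl group (acid 15) and this to the methyl ester 13; the free hydroxyl on C6 is traced back to the silyl ether of 13. Nothing of the skeleton is cut here. The two groups are added because the ester blocks C4' during prenyl transfer and the silyl ether masks the benzofuranol during organometallic steps. The forward steps must remove both without acid: hydroxide cleaves the silyl ether (14) and the ester (15), and heat expels CO2 from the 2,6-dihydroxybenzoic acid.

**13 back to 11.** The C2'–C1'' and C6'–C1'' bonds are cut and C3'' of each prenyl unit is reconnected to the neighbouring oxygen, giving the bis(1,1-dimethylallyl) ether 11. These are the only two carbon–carbon bonds of ring B that a purchased phloroglucinol derivative lacks. Cutting them this way turns a regiochemical problem of C-alkylation into O-alkylation of two equivalent phenols. The forward reaction is a double [3,3] shift through the mono-rearranged phenol 12; it must deliver each allyl unit to C2' or C6' with allylic inversion and leave C4' untouched.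

**11 back to 7 and 10.** The two O–C(tertiary) bonds are cut. A tertiary allylic ether of a phenol cannot be made by displacement on a tertiary halide, so the forward step is a palladium-catalysed allylic etherification of diol 7 with carbonate 10, which favours the branched ether. Carbonate 10 comes from 2-methylbut-3-en-2-ol (8) through its lithium alkoxide 9.

**7 back to 6 and 4.** The biaryl bond C2–C1' is cut. At this stage C1' still has two ortho hydrogens, so the cross-coupling is unhindered, and both halves are simple: aryl triflate 6 and benzofuran-2-yl boronate 4. The forward Suzuki coupling must tolerate two free, chelated phenols and a methyl ester.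

**6 back to 5; 4 back to 2 and 1.** Triflate 6 comes from 5 by sulfonylation of the one hydroxyl that is not hydrogen-bonded to the ester. Boronate 4 comes from silyl ether 2 by deprotonation of C2–H (lithio species 3) and borylation, and 2 from benzofuran-6-ol (1).

## Alternatives that were turned down

**Alternative 1:** Ring B is taken apart entirely, with C4' and C5' coming from an alkoxyacetylene and the remaining four ring carbons from a cyclobutenone.
- Key step: 3-[6-(triisopropylsilyloxy)benzofuran-2-yl]-2,4-bis(3-methylbut-2-enyl)cyclobut-2-en-1-one A2 would be heated with ethoxyacetylene A3. Four-electron ring opening to a vinylketene, [2+2] cycloaddition with the alkyne, a second ring opening and six-electron closure, then tautomerisation, would give 5-ethoxy-3-[6-(triisopropylsilyloxy)benzofuran-2-yl]-2,4-bis(3-methylbut-2-enyl)phenol A1 in one operation.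
- For it: the substitution pattern of ring B is fixed by the mechanism, and both prenyl groups and the benzofuran are in place before the ring exists. No biaryl coupling and no prenylation regiochemistry arise. On regiocontrol and convergence it is at least as strong as the chosen route.
- Against it: A2 is a densely substituted, sensitive four-membered ketone that needs several steps of its own. Its prenyl olefins and the benzofuran C2=C3 bond can compete with A3 as ketene partners. Most seriously, A1 carries the C5' oxygen as an ethyl ether; cleaving it needs a boron or aluminium halide or a hot thiolate, and the Lewis acids would close the prenylphenols to chromans.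
- Comparison: the chosen route buys ring B with its oxygens in place as 5, makes only the two aryl–prenyl bonds in the key step and finishes with base and heat. It gives up the convergence of the benzannulation for a short, conventional path to the key-step precursor.

**Alternative 2:** Ring B is built non-aromatic, by cutting C1'–C6' and C4'–C5' of a cyclohexane-1,3-dione.
- Key step: sodium ethoxide would add diethyl 2-(3-methylbut-2-enyl)propanedioate A6 to the β-carbon of (E)-3-{[6-(methoxymethoxy)benzofuran-2-yl]methylidene}-6-methylhept-5-en-2-one A5. The methyl ketone would then condense onto one ester to give ethyl 6-[6-(methoxymethoxy)benzofuran-2-yl]-1,5-bis(3-methylbut-2-enyl)-2,4-dioxocyclohexane-1-carboxylate A4. Ester removal and dehydrogenation would follow.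
- For it: cheap reagents, no transition metal, and both prenyl groups belong to the building blocks, so their positions are beyond doubt. On raw-material cost it is stronger than the chosen route, and on positional certainty it is equal.
- Against it: the Michael step joins a fully substituted malonate carbon to the β-carbon of an α-branched β-aryl enone, a crowded and reversible addition. A4 is two hydrogens short of a resorcinol, and every usual dehydrogenation (halogenation–elimination, iodine, quinones, hot palladium) attacks trisubstituted alkenes or the electron-rich benzofuran. The acetal must then be removed with acid beside two prenylphenols.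
- Comparison: the chosen route keeps ring B aromatic throughout, so no oxidation is needed, and its key step is a redox-neutral isomerisation.

**Alternative 3:** The furan C2=C3 bond is cut, so that the heterocycle closes last.
- Key step: low-valent titanium (TiCl3 reduced with zinc dust) would couple the aldehyde carbon and the ester carbonyl carbon of 2-formyl-5-(methoxymethoxy)phenyl 3,5-bis(methoxymethoxy)-2,6-bis(3-methylbut-2-enyl)benzoate A8 and deoxygenate the adduct. The product would be 2-[3,5-bis(methoxymethoxy)-2,6-bis(3-methylbut-2-enyl)phenyl]-6-(methoxymethoxy)benzofuran A7.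
- For it: no biaryl cross-coupling at all, since the C2–C1' bond is already present as the carbonyl–aryl bond of the benzoate. The closure is intramolecular and is an established way to 2-arylbenzofurans. On avoiding palladium coupling next to a hindered position it is stronger than the chosen route.
- Against it: the real problem, a benzoic acid with prenyl groups on both ortho carbons and oxygens on both meta carbons, is moved into the acid half of A8 and not solved. The ester carbonyl of A8 is shielded by two ortho prenyl groups, so both its formation and the titanium-mediated coupling should be slow. Lewis-acidic titanium chlorides threaten the acetals and olefins, and three acetals must be removed with acid at the end.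
- Comparison: the chosen route solves the placement of the prenyl groups in its key step and ends without acid.

Key step: step 7

## Route

**Step 1**
Reactants: 1 benzofuran-6-ol
Product: 2 6-(triisopropylsilyloxy)benzofuran
Conditions: TIPSCl, imidazole, DMF, rt
Reagents that add atoms: chlorotriisopropylsilane, CC(C)[Si](Cl)(C(C)C)C(C)C
Why: Standard silylation of a phenol; the bulky silyl ether does not direct ortho-lithiation, should survive mild aqueous base and neutral heating, and falls to hydroxide at the end.

**Step 2**
Reactants: 2 6-(triisopropylsilyloxy)benzofuran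
Product: 4 2-(4,4,5,5-tetramethyl-1,3,2-dioxaborolan-2-yl)-6-(triisopropylsilyloxy)benzofuran, via 2-lithiobenzofuran 3 (not isolated)
Conditions: n-BuLi, THF, −78 °C; i-PrOBpin, −78 °C → rt; AcOH
Reagents that add atoms: 2-isopropoxy-4,4,5,5-tetramethyl-1,3,2-dioxaborolane, CC(C)OB1OC(C)(C)C(C)(C)O1
Why: C2–H is the most acidic C–H bond of a benzofuran, so deprotonation and trapping with the borate ester (lithiation–borylation) should give the 2-boronate, and the pinacol ester is chosen because it resists protodeboronation better than the free boronic acid.

**Step 3**
Reactants: 5 methyl 2,4,6-trihydroxybenzoate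
Product: 6 methyl 2,6-dihydroxy-4-{[(trifluoromethyl)sulfonyl]oxy}benzoate
Conditions: PhNTf2 (1 equiv), Et3N, CH2Cl2, 0 °C → rt
Reagents that add atoms: N-phenylbis(trifluoromethanesulfonimide), O=S(=O)(N(c1ccccc1)S(=O)(=O)C(F)(F)F)C(F)(F)F
Why: Chemoselective O-triflation of a polyphenol: the 4-hydroxyl is the only one not hydrogen-bonded to the ester and is the most acidic (para to the carbonyl), so one equivalent of the mild triflyl donor should sulfonylate it alone.

**Step 4**
Reactants: 6 methyl 2,6-dihydroxy-4-{[(trifluoromethyl)sulfonyl]oxy}benzoate; 4 2-(4,4,5,5-tetramethyl-1,3,2-dioxaborolan-2-yl)-6-(triisopropylsilyloxy)benzofuran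
Product: 7 methyl 2,6-dihydroxy-4-[6-(triisopropylsilyloxy)benzofuran-2-yl]benzoate
Conditions: Pd(OAc)2 (cat.), SPhos, K3PO4, THF/H2O, 50 °C
Reagents that add atoms: none
Why: Suzuki–Miyaura coupling of an aryl triflate activated by the para ester with a heteroaryl boronate; the coupling site has two ortho hydrogens, the phenols are meta to the triflate and do not deactivate it by resonance, and the chelated methyl ester resists hydrolysis under these conditions.

**Step 5**
Reactants: 8 2-methylbut-3-en-2-ol
Product: 10 tert-butyl 2-methylbut-3-en-2-yl carbonate, via lithium alkoxide 9 (not isolated)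
Conditions: n-BuLi, THF, −78 → 0 °C; Boc2O, 0 °C → rt
Reagents that add atoms: di-tert-butyl dicarbonate, CC(C)(C)OC(=O)OC(=O)OC(C)(C)C
Why: Acylation of a tertiary lithium alkoxide with the dicarbonate is the usual way to the mixed carbonate that serves as the 1,1-dimethylallyl donor.

**Step 6**
Reactants: 7 methyl 2,6-dihydroxy-4-[6-(triisopropylsilyloxy)benzofuran-2-yl]benzoate; 10 tert-butyl 2-methylbut-3-en-2-yl carbonate
Product: 11 methyl 2,6-bis(2-methylbut-3-en-2-yloxy)-4-[6-(triisopropylsilyloxy)benzofuran-2-yl]benzoate
Conditions: Pd(PPh3)4 (cat.), 10 (excess), THF, 0 °C → rt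
Reagents that add atoms: none
Why: Decarboxylative palladium-catalysed allylic etherification (Tsuji–Trost type): zerovalent palladium ionises 10 with loss of CO2, the tert-butoxide set free deprotonates the chelated phenol, and the phenoxide attacks the more substituted terminus of the 1,1-dimethyl-π-allyl complex under kinetic control at low temperature, at both oxygens in turn.

**Step 7**
Reactants: 11 methyl 2,6-bis(2-methylbut-3-en-2-yloxy)-4-[6-(triisopropylsilyloxy)benzofuran-2-yl]benzoate
Product: 13 methyl 2,6-dihydroxy-3,5-bis(3-methylbut-2-enyl)-4-[6-(triisopropylsilyloxy)benzofuran-2-yl]benzoate, via mono-rearranged phenol 12 (not isolated)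
Conditions: PhMe (degassed), 120 °C, sealed tube
Reagents that add atoms: none
Why: Each aryl 1,1-dimethylallyl ether should undergo a concerted, suprafacial aromatic Claisen ([3,3] sigmatropic) shift through a chair-like six-membered transition state, in which the terminal CH2 of the allyl unit bonds to the free ortho carbon as the tertiary C–O bond breaks, and the resulting ortho-dienone tautomerises to the phenol, first to 12 and after the second shift to 13. The closest known reaction type is the thermal ortho-Claisen rearrangement of aryl 1,1-dimethylallyl ethers to ortho-prenylphenols on substrates whose other ortho position carries a removable blocking group. No ring is closed and no stereocentre is formed, so there is no mode of closure and no stereocontrol element to consider. The selectivity needed is positional: each allyl unit must end on C2' or C6' and not on C4', and it must arrive with allylic inversion so that the branched ether becomes the linear prenyl group. The ester on C4' secures the first point, because a shift to that carbon gives a dienone with a quaternary centre that cannot enolise and returns to the ether by the reverse shift, whereas the dienone formed at C2' or C6' aromatises irreversibly; the concerted mechanism secures the second. The weak tertiary allylic C–O bond lowers the barrier, so the shift should run at a temperature at which the non-ionising solvent toluene suppresses heterolysis of the ether. Each new phenol is held at once in a hydrogen bond to the ester, which lowers its tendency to add to the neighbouring prenyl double bond. The crowding around C1' is tolerated because it is created intramolecularly by attack of an unsubstituted CH2 terminus.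

**Step 8**
Reactants: 13 methyl 2,6-dihydroxy-3,5-bis(3-methylbut-2-enyl)-4-[6-(triisopropylsilyloxy)benzofuran-2-yl]benzoate
Product: 15 2,6-dihydroxy-4-(6-hydroxybenzofuran-2-yl)-3,5-bis(3-methylbut-2-enyl)benzoic acid, via desilylated ester 14 (not isolated)
Conditions: KOH, MeOH/H2O (degassed), reflux; then 1 M HCl, 0 °C
Reagents that add atoms: potassium hydroxide, [K+].[OH-]
Why: Hydroxide should first cleave the aryl silyl ether (attack at silicon, phenoxide leaving group) and then, more slowly, saponify the hindered ester; neither the prenyl groups nor the benzofuran react with base, and any acid that already loses CO2 here is simply the target.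

**Step 9**
Reactants: 15 2,6-dihydroxy-4-(6-hydroxybenzofuran-2-yl)-3,5-bis(3-methylbut-2-enyl)benzoic acid
Product: 16 mulberrofuran V, 5-(6-hydroxybenzofuran-2-yl)-4,6-bis(3-methylbut-2-enyl)benzene-1,3-diol
Conditions: DMF (degassed), 110 °C
Reagents that add atoms: none
Why: Thermal protodecarboxylation of a 2,6-dihydroxybenzoic acid: the carboxyl-bearing carbon is ortho to two hydroxyls and is protonated easily, after which CO2 leaves; the weakly basic solvent buffers the acid so that the prenylphenols should not cyclise.

## Compound list

1 | benzofuran-6-ol | Oc1ccc2ccoc2c1 | starting material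
2 | 6-(triisopropylsilyloxy)benzofuran | CC(C)[Si](Oc1ccc2ccoc2c1)(C(C)C)C(C)C | intermediate
3 | [6-(triisopropylsilyloxy)benzofuran-2-yl]lithium | [Li]c1cc2ccc(O[Si](C(C)C)(C(C)C)C(C)C)cc2o1 | intermediate (not isolated)
4 | 2-(4,4,5,5-tetramethyl-1,3,2-dioxaborolan-2-yl)-6-(triisopropylsilyloxy)benzofuran | CC(C)[Si](Oc1ccc2cc(B3OC(C)(C)C(C)(C)O3)oc2c1)(C(C)C)C(C)C | intermediate
5 | methyl 2,4,6-trihydroxybenzoate | COC(=O)c1c(O)cc(O)cc1O | starting material
6 | methyl 2,6-dihydroxy-4-{[(trifluoromethyl)sulfonyl]oxy}benzoate | COC(=O)c1c(O)cc(OS(=O)(=O)C(F)(F)F)cc1O | intermediate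
7 | methyl 2,6-dihydroxy-4-[6-(triisopropylsilyloxy)benzofuran-2-yl]benzoate | COC(=O)c1c(O)cc(-c2cc3ccc(O[Si](C(C)C)(C(C)C)C(C)C)cc3o2)cc1O | intermediate
8 | 2-methylbut-3-en-2-ol | C=CC(C)(C)O | starting material
9 | lithium 2-methylbut-3-en-2-olate | [Li+].[O-]C(C)(C)C=C | intermediate (not isolated)
10 | tert-butyl 2-methylbut-3-en-2-yl carbonate | C=CC(C)(C)OC(=O)OC(C)(C)C | intermediate
11 | methyl 2,6-bis(2-methylbut-3-en-2-yloxy)-4-[6-(triisopropylsilyloxy)benzofuran-2-yl]benzoate | COC(=O)c1c(OC(C)(C)C=C)cc(-c2cc3ccc(O[Si](C(C)C)(C(C)C)C(C)C)cc3o2)cc1OC(C)(C)C=C | intermediate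
12 | methyl 2-hydroxy-3-(3-methylbut-2-enyl)-6-(2-methylbut-3-en-2-yloxy)-4-[6-(triisopropylsilyloxy)benzofuran-2-yl]benzoate | COC(=O)c1c(O)c(CC=C(C)C)c(-c2cc3ccc(O[Si](C(C)C)(C(C)C)C(C)C)cc3o2)cc1OC(C)(C)C=C | intermediate (not isolated)
13 | methyl 2,6-dihydroxy-3,5-bis(3-methylbut-2-enyl)-4-[6-(triisopropylsilyloxy)benzofuran-2-yl]benzoate | COC(=O)c1c(O)c(CC=C(C)C)c(-c2cc3ccc(O[Si](C(C)C)(C(C)C)C(C)C)cc3o2)c(CC=C(C)C)c1O | intermediate
14 | methyl 2,6-dihydroxy-4-(6-hydroxybenzofuran-2-yl)-3,5-bis(3-methylbut-2-enyl)benzoate | COC(=O)c1c(O)c(CC=C(C)C)c(-c2cc3ccc(O)cc3o2)c(CC=C(C)C)c1O | intermediate (not isolated)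
15 | 2,6-dihydroxy-4-(6-hydroxybenzofuran-2-yl)-3,5-bis(3-methylbut-2-enyl)benzoic acid | O=C(O)c1c(O)c(CC=C(C)C)c(-c2cc3ccc(O)cc3o2)c(CC=C(C)C)c1O | intermediate
16 | mulberrofuran V, 5-(6-hydroxybenzofuran-2-yl)-4,6-bis(3-methylbut-2-enyl)benzene-1,3-diol | CC(C)=CCc1c(O)cc(O)c(CC=C(C)C)c1-c1cc2ccc(O)cc2o1 | target

## Step count and risks

Total step count: 9. Longest linear sequence: 7 steps (steps 1, 2, 4, 6, 7, 8 and 9, from benzofuran-6-ol 1).

**Step 7 (key step).**
- Risk: heterolysis of the tertiary allylic C–O bond, since the aryloxide of a salicylate-type phenol is a fair leaving group. This would lead to loss of the allyl unit as diene or to recombination at the primary terminus. A second risk is onward travel of an allyl group (shift to C4', then a Cope shift to the para carbon), which would put a 1,1-dimethylallyl group on the ring. Traces of acid on the glass would also promote closure of a prenylphenol to a chroman.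
- Fallback: abandon the O-to-C transfer and put the prenyl groups on carbon before the biaryl bond is made. Starting from 5, C-alkylation with prenyl bromide in cold aqueous KOH should give methyl 2,4,6-trihydroxy-3,5-bis(3-methylbut-2-enyl)benzoate F1. Triflation of its non-chelated hydroxyl (PhNTf2, Et3N) should give methyl 2,6-dihydroxy-3,5-bis(3-methylbut-2-enyl)-4-{[(trifluoromethyl)sulfonyl]oxy}benzoate F2. Suzuki coupling of F2 with boronate 4 (Pd(OAc)2, SPhos, K3PO4) would then rejoin the route at 13. The price is a doubly ortho-substituted coupling, which is what the main route avoids.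

**Step 6.**
- Risk: sluggish etherification of the second, chelated and now crowded phenol, combined with re-ionisation of the branched ether by zerovalent palladium. That would lead to isomerisation to the linear prenyl ether or to C-allylation.
- Fallback: build the tertiary ether from an alkyne. Starting from 7, copper-catalysed propargylation (3-chloro-3-methylbut-1-yne, CuCl2 cat., DBU, MeCN, 0 °C) should give methyl 2,6-bis(2-methylbut-3-yn-2-yloxy)-4-[6-(triisopropylsilyloxy)benzofuran-2-yl]benzoate F3. Semihydrogenation (H2, Pd/CaCO3 poisoned with Pb(OAc)2, quinoline, EtOAc) would then rejoin the route at 11.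

**Step 4.**
- Risk: protodeboronation of the electron-rich benzofuran-2-yl boronate in aqueous base outrunning transmetalation, together with cleavage of the triflate at sulfur and partial loss of the silyl group.
- Fallback: reverse the polarity of the partners. Starting from 6, Miyaura borylation (B2pin2, PdCl2(dppf), KOAc, dioxane, 80 °C) should give methyl 2,6-dihydroxy-4-(4,4,5,5-tetramethyl-1,3,2-dioxaborolan-2-yl)benzoate F4, an aryl boronate far less prone to protodeboronation. Starting from 2, the lithio species 3 is quenched with 1,2-dibromo-1,1,2,2-tetrachloroethane to give 2-bromo-6-(triisopropylsilyloxy)benzofuran F5. Suzuki coupling of F4 with F5 (PdCl2(dppf), K3PO4, dioxane/H2O) would rejoin the route at 7.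

**Step 8.**
- Risk: slow attack of hydroxide at an ester carbonyl flanked by two phenoxides, so that the long exposure to hot alkali leads to oxidative degradation of the electron-rich triphenol.
- Fallback: cleave the ester at the methyl carbon. Starting from 13, LiI in refluxing pyridine (SN2 demethylation) and a cold dilute acid work-up should give 2,6-dihydroxy-3,5-bis(3-methylbut-2-enyl)-4-[6-(triisopropylsilyloxy)benzofuran-2-yl]benzoic acid F6. Heating in DMF at 110 °C should decarboxylate it to 4,6-bis(3-methylbut-2-enyl)-5-[6-(triisopropylsilyloxy)benzofuran-2-yl]benzene-1,3-diol F7. Bu4NF in THF at 0 °C would then remove the silyl group and reach the target 16.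

## Further compounds

F1 | step 7 | methyl 2,4,6-trihydroxy-3,5-bis(3-methylbut-2-enyl)benzoate | COC(=O)c1c(O)c(CC=C(C)C)c(O)c(CC=C(C)C)c1O
F2 | step 7 | methyl 2,6-dihydroxy-3,5-bis(3-methylbut-2-enyl)-4-{[(trifluoromethyl)sulfonyl]oxy}benzoate | COC(=O)c1c(O)c(CC=C(C)C)c(OS(=O)(=O)C(F)(F)F)c(CC=C(C)C)c1O
F3 | step 6 | methyl 2,6-bis(2-methylbut-3-yn-2-yloxy)-4-[6-(triisopropylsilyloxy)benzofuran-2-yl]benzoate | COC(=O)c1c(OC(C)(C)C#C)cc(-c2cc3ccc(O[Si](C(C)C)(C(C)C)C(C)C)cc3o2)cc1OC(C)(C)C#C
F4 | step 4 | methyl 2,6-dihydroxy-4-(4,4,5,5-tetramethyl-1,3,2-dioxaborolan-2-yl)benzoate | COC(=O)c1c(O)cc(B2OC(C)(C)C(C)(C)O2)cc1O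
F5 | step 4 | 2-bromo-6-(triisopropylsilyloxy)benzofuran | CC(C)[Si](Oc1ccc2cc(Br)oc2c1)(C(C)C)C(C)C
F6 | step 8 | 2,6-dihydroxy-3,5-bis(3-methylbut-2-enyl)-4-[6-(triisopropylsilyloxy)benzofuran-2-yl]benzoic acid | O=C(O)c1c(O)c(CC=C(C)C)c(-c2cc3ccc(O[Si](C(C)C)(C(C)C)C(C)C)cc3o2)c(CC=C(C)C)c1O
F7 | step 8 | 4,6-bis(3-methylbut-2-enyl)-5-[6-(triisopropylsilyloxy)benzofuran-2-yl]benzene-1,3-diol | CC(C)=CCc1c(O)cc(O)c(CC=C(C)C)c1-c1cc2ccc(O[Si](C(C)C)(C(C)C)C(C)C)cc2o1
A1 | alternative 1 | 5-ethoxy-3-[6-(triisopropylsilyloxy)benzofuran-2-yl]-2,4-bis(3-methylbut-2-enyl)phenol | CCOc1cc(O)c(CC=C(C)C)c(-c2cc3ccc(O[Si](C(C)C)(C(C)C)C(C)C)cc3o2)c1CC=C(C)C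
A2 | alternative 1 | 3-[6-(triisopropylsilyloxy)benzofuran-2-yl]-2,4-bis(3-methylbut-2-enyl)cyclobut-2-en-1-one (racemic) | O=C1C(CC=C(C)C)C(-c2cc3ccc(O[Si](C(C)C)(C(C)C)C(C)C)cc3o2)=C1CC=C(C)C
A3 | alternative 1 | ethoxyacetylene (ethoxyethyne) | C#COCC
A4 | alternative 2 | ethyl 6-[6-(methoxymethoxy)benzofuran-2-yl]-1,5-bis(3-methylbut-2-enyl)-2,4-dioxocyclohexane-1-carboxylate (mixture of diastereomers) | CCOC(=O)C1(CC=C(C)C)C(=O)CC(=O)C(CC=C(C)C)C1c1cc2ccc(OCOC)cc2o1
A5 | alternative 2 | (E)-3-{[6-(methoxymethoxy)benzofuran-2-yl]methylidene}-6-methylhept-5-en-2-one | CC(=O)/C(CC=C(C)C)=C/c1cc2ccc(OCOC)cc2o1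
A6 | alternative 2 | diethyl 2-(3-methylbut-2-enyl)propanedioate | CCOC(=O)C(CC=C(C)C)C(=O)OCC
A7 | alternative 3 | 2-[3,5-bis(methoxymethoxy)-2,6-bis(3-methylbut-2-enyl)phenyl]-6-(methoxymethoxy)benzofuran | CC(C)=CCc1c(OCOC)cc(OCOC)c(CC=C(C)C)c1-c1cc2ccc(OCOC)cc2o1
A8 | alternative 3 | 2-formyl-5-(methoxymethoxy)phenyl 3,5-bis(methoxymethoxy)-2,6-bis(3-methylbut-2-enyl)benzoate | COCOc1ccc(C=O)c(OC(=O)c2c(CC=C(C)C)c(OCOC)cc(OCOC)c2CC=C(C)C)c1
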